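## Retrosynthetic overview

1. Target ⇒ C3–CH2Ar bond: trans-selective benzylation of the dianion of a phenolic (R)-4-benzyl-γ-butyrolactone with 3,4,5-trimethoxybenzyl bromide.
2. That lactone ⇒ one hydrogenolysis/decarboxylation of a benzyl 2-oxooxolane-3-carboxylate carrying an O-benzyl syringyl group.
3. That ester ⇒ copper-catalysed opening of the cyclopropane of benzyl 2-oxo-3-oxabicyclo[3.1.0]hexane-1-carboxylate by a syringyl Grignard reagent.
4. The bicycle ⇒ dibenzyl malonate + (R)-epichlorohydrin; the epoxide carbon is the only purchased stereocentre.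
5. Ring order: cyclopropane and γ-lactone form together in one flask; the cyclopropane is then spent to install the C4 benzyl group; both arenes are bought.

Assumption: the SMILES is read as the trans (3R,4R) lactone; 4-bromo-2,6-dimethoxyphenol, dibenzyl malonate, (R)-epichlorohydrin, 3,4,5-trimethoxybenzyl bromide and 1.0 M NaOBn in BnOH are purchased.

## Route

Step 1
Reactants: 1 4-bromo-2,6-dimethoxyphenol
Product: 2 5-bromo-2-(benzyloxy)-1,3-dimethoxybenzene
Conditions: BnBr (1.1 equiv), K2CO3 (1.5 equiv), DMF, 60 °C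
Reagents that add atoms: benzyl bromide, BrCc1ccccc1
Why: Williamson ether synthesis (phenoxide SN2 on a benzylic bromide); the benzyl ether masks the phenol for Grignard formation and later leaves in the same hydrogenolysis as the benzyl ester.

Step 2
Reactants: 3 dibenzyl malonate; 4 (R)-epichlorohydrin
Product: 6 benzyl (1R,5R)-2-oxo-3-oxabicyclo[3.1.0]hexane-1-carboxylate, via dibenzyl [(2R)-oxiran-2-ylmethyl]malonate 5 (not isolated)
Conditions: NaOBn (1.0 M in BnOH, 1.15 equiv), 3 (1.2 equiv), THF, 0 °C → rt; then 4 (1.0 equiv), 65 °C, 16 h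
Reagents that add atoms: none
Why: Malonate–epichlorohydrin tandem alkylation / 3-exo-tet cyclopropanation / lactonization: the malonate anion opens the epoxide of 4 at CH2, the chlorohydrin alkoxide recloses to epoxide 5, the re-formed malonate anion opens 5 intramolecularly with inversion at the stereocentre, and the released cis CH2O– lactonizes onto the neighbouring ester, so cyclopropane and lactone form in one operation, the (R) centre of 4 becomes C5 of 6 and the cis ring fusion fixes C1; benzyloxide in benzyl alcohol keeps the ester exchange degenerate and the lactonization reversible.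

Step 3
Reactants: 6 benzyl (1R,5R)-2-oxo-3-oxabicyclo[3.1.0]hexane-1-carboxylate; 2 5-bromo-2-(benzyloxy)-1,3-dimethoxybenzene
Product: 8 benzyl (3R,4R)-4-[4-(benzyloxy)-3,5-dimethoxybenzyl]-2-oxooxolane-3-carboxylate, via [4-(benzyloxy)-3,5-dimethoxyphenyl]magnesium bromide 7 (not isolated)
Conditions: 2 (1.4 equiv), Mg, I2 (cat.), THF, 50 °C; then CuBr·SMe2 (10 mol%), 6, THF, −40 → −15 °C; 1 M HCl
Reagents that add atoms: none
Why: Copper-catalysed homoconjugate addition of an aryl Grignard reagent to a doubly activated cyclopropane: the arylcopper attacks the unhindered C6 methylene and cleaves C1–C6 to a malonate-type enolate, so C5 of 6 is untouched and becomes (R)-C4 of the lactone, while C3 protonates to the trans isomer and is erased in the next step anyway.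

Step 4
Reactants: 8 benzyl (3R,4R)-4-[4-(benzyloxy)-3,5-dimethoxybenzyl]-2-oxooxolane-3-carboxylate
Product: 10 (4R)-4-(4-hydroxy-3,5-dimethoxybenzyl)oxolan-2-one, via (3S,4R)-4-(4-hydroxy-3,5-dimethoxybenzyl)-2-oxooxolane-3-carboxylic acid 9 (not isolated)
Conditions: H2 (1 atm), 10% Pd/C, EtOAc, rt; filter; toluene, 110 °C
Reagents that add atoms: none
Why: Hydrogenolysis cleaves the benzyl ester and the aryl benzyl ether together, and the resulting 2-oxo-3-carboxylic acid loses CO2 on heating through the usual six-membered transition state (malonic-type thermal decarboxylation); C4 is not involved.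

Step 5
Reactants: 10 (4R)-4-(4-hydroxy-3,5-dimethoxybenzyl)oxolan-2-one; 11 3,4,5-trimethoxybenzyl bromide
Product: 13 (3R,4R)-4-(4-hydroxy-3,5-dimethoxybenzyl)-3-(3,4,5-trimethoxybenzyl)oxolan-2-one, via dilithium phenoxide enolate 12 (not isolated)
Conditions: LDA (2.1 equiv), THF, −78 °C; 11 (1.05 equiv), −78 → −30 °C; 1 M HCl
Reagents that add atoms: none
Why: Dianion alkylation of a lactone enolate: the second-formed, more basic enolate carbon reacts with the benzylic bromide far faster than the hindered lithium phenoxide, and the electrophile approaches anti to the C4 benzyl group (kinetic trans-selective α-alkylation of a β-substituted γ-butyrolactone), which sets C3 as R.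

## Compound list

1 | 4-bromo-2,6-dimethoxyphenol | COc1cc(Br)cc(OC)c1O | starting material
2 | 5-bromo-2-(benzyloxy)-1,3-dimethoxybenzene | COc1cc(Br)cc(OC)c1OCc1ccccc1 | intermediate
3 | dibenzyl malonate (dibenzyl propanedioate) | O=C(CC(=O)OCc1ccccc1)OCc1ccccc1 | starting material
4 | (R)-epichlorohydrin, (2R)-2-(chloromethyl)oxirane | ClC[C@H]1CO1 | starting material
5 | dibenzyl 2-{[(2R)-oxiran-2-yl]methyl}propanedioate | O=C(OCc1ccccc1)C(C[C@@H]1CO1)C(=O)OCc1ccccc1 | intermediate (not isolated)
6 | benzyl (1R,5R)-2-oxo-3-oxabicyclo[3.1.0]hexane-1-carboxylate (same spatial arrangement as the (1S,5R) methyl and ethyl esters; C1 reads R because CO2Bn outranks the lactone carbonyl) | O=C1OC[C@@H]2C[C@]12C(=O)OCc1ccccc1 | intermediate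
7 | [4-(benzyloxy)-3,5-dimethoxyphenyl]magnesium bromide | COc1cc([Mg]Br)cc(OC)c1OCc1ccccc1 | intermediate (not isolated)
8 | benzyl (3R,4R)-4-{[4-(benzyloxy)-3,5-dimethoxyphenyl]methyl}-2-oxooxolane-3-carboxylate (trans) | COc1cc(C[C@H]2COC(=O)[C@@H]2C(=O)OCc2ccccc2)cc(OC)c1OCc1ccccc1 | intermediate
9 | (3S,4R)-4-[(4-hydroxy-3,5-dimethoxyphenyl)methyl]-2-oxooxolane-3-carboxylic acid | COc1cc(C[C@H]2COC(=O)[C@@H]2C(O)=O)cc(OC)c1O | intermediate (not isolated)
10 | (4R)-4-[(4-hydroxy-3,5-dimethoxyphenyl)methyl]oxolan-2-one | COc1cc(C[C@H]2COC(=O)C2)cc(OC)c1O | intermediate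
11 | 3,4,5-trimethoxybenzyl bromide, 5-(bromomethyl)-1,2,3-trimethoxybenzene | COc1cc(CBr)cc(OC)c1OC | starting material
12 | dilithium salt of 10 (lithium phenoxide, lithium lactone enolate; 4R) | COc1cc(C[C@H]2COC(O[Li])=C2)cc(OC)c1O[Li] | intermediate (not isolated)
13 | (3R,4R)-4-[(4-hydroxy-3,5-dimethoxyphenyl)methyl]-3-[(3,4,5-trimethoxyphenyl)methyl]oxolan-2-one (trans) | COc1cc(C[C@H]2COC(=O)[C@@H]2Cc2cc(OC)c(OC)c(OC)c2)cc(OC)c1O | target

## Step count and risks

Total steps: 5. Longest linear sequence: 4 (steps 2, 3, 4, 5; equally 1, 3, 4, 5).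

**Step 2 (most at risk).** The bicyclization is well established for methyl, ethyl and tert-butyl malonates but the benzyl ester version is an extension. Possible failures are the 5-(chloromethyl) lactone by-product, incomplete conversion, and some loss of ee through direct chloride displacement; a few percent of the wrong enantiomer would be removed by recrystallising 10 or 13. The fallback sets out from 4 and comes back at 10, and swaps the hydrogenolytic ester removal for a Krapcho reaction. Compound 4 with dimethyl malonate (COC(=O)CC(=O)OC) and NaOMe in MeOH at reflux gives methyl (1S,5R)-2-oxo-3-oxabicyclo[3.1.0]hexane-1-carboxylate F1. Opening of this with Grignard reagent 7 and CuBr·SMe2 as in step 3 gives methyl (3S,4R)-4-{[4-(benzyloxy)-3,5-dimethoxyphenyl]methyl}-2-oxooxolane-3-carboxylate F2. Krapcho dealkoxycarbonylation (LiCl, wet DMSO, 140 °C) gives (4R)-4-{[4-(benzyloxy)-3,5-dimethoxyphenyl]methyl}oxolan-2-one F3, and hydrogenolysis (H2, 10% Pd/C, EtOAc) returns to 10. This costs two extra steps.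

**Step 3.** The aryl Grignard reagent may add 1,2 to the lactone or the benzyl ester, or the electron-rich Grignard may form sluggishly. The fallback sets out from 6 and comes back at 9, and makes the C–C bond by electrophilic aromatic substitution instead of an organometallic. Compound 6 with 2,6-dimethoxyphenol (COc1cccc(OC)c1O) and Sc(OTf)3 (10 mol%) in HFIP at 50 °C should undergo Friedel–Crafts-type homoconjugate opening at the unhindered cyclopropane CH2 by the para position of the phenol. This is untested on this substrate; the closest precedent is acid-promoted arylative opening of acceptor cyclopropanes in HFIP, and attack at the ring-fusion CH would be the competing regiochemistry. The product is benzyl (3R,4R)-4-[(4-hydroxy-3,5-dimethoxyphenyl)methyl]-2-oxooxolane-3-carboxylate F4, which under the step 4 conditions gives acid 9 and then 10. Step 1 and the benzyl ether are then not needed.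

**Step 5.** The dianion may O-benzylate at the phenoxide, dissolve poorly, or dialkylate. The fallback sets out from 10 and comes back at 13, and uses a protected monoanion instead. Compound 10 with TBSCl and imidazole in DMF gives (4R)-4-({4-[(tert-butyldimethylsilyl)oxy]-3,5-dimethoxyphenyl}methyl)oxolan-2-one F5. LDA (1.1 equiv) in THF at −78 °C followed by 11 gives (3R,4R)-4-({4-[(tert-butyldimethylsilyl)oxy]-3,5-dimethoxyphenyl}methyl)-3-[(3,4,5-trimethoxyphenyl)methyl]oxolan-2-one F6. TBAF buffered with AcOH in THF at 0 °C then gives 13.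

Further compounds

F1 | step 2 | methyl (1S,5R)-2-oxo-3-oxabicyclo[3.1.0]hexane-1-carboxylate | O=C1OC[C@@H]2C[C@]12C(=O)OC
F2 | step 2 | methyl (3S,4R)-4-{[4-(benzyloxy)-3,5-dimethoxyphenyl]methyl}-2-oxooxolane-3-carboxylate | COc1cc(C[C@H]2COC(=O)[C@@H]2C(=O)OC)cc(OC)c1OCc1ccccc1
F3 | step 2 | (4R)-4-{[4-(benzyloxy)-3,5-dimethoxyphenyl]methyl}oxolan-2-one | COc1cc(C[C@H]2COC(=O)C2)cc(OC)c1OCc1ccccc1
F4 | step 3 | benzyl (3R,4R)-4-[(4-hydroxy-3,5-dimethoxyphenyl)methyl]-2-oxooxolane-3-carboxylate | COc1cc(C[C@H]2COC(=O)[C@@H]2C(=O)OCc2ccccc2)cc(OC)c1O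
F5 | step 5 | (4R)-4-({4-[(tert-butyldimethylsilyl)oxy]-3,5-dimethoxyphenyl}methyl)oxolan-2-one | COc1cc(C[C@H]2COC(=O)C2)cc(OC)c1O[Si](C)(C)C(C)(C)C
F6 | step 5 | (3R,4R)-4-({4-[(tert-butyldimethylsilyl)oxy]-3,5-dimethoxyphenyl}methyl)-3-[(3,4,5-trimethoxyphenyl)methyl]oxolan-2-one | COc1cc(C[C@H]2COC(=O)[C@@H]2Cc2cc(OC)c(OC)c(OC)c2)cc(OC)c1O[Si](C)(C)C(C)(C)C
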